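**Retrosynthetic overview** (chromene numbering O1, C2, C3, C4, C4a, C5–C8, C8a for the pyran-bearing unit)
1. The last step removes two MOM acetals. Before that, the pyran ring O1–C2Me2–C3=C4–C4a=C8a is cut at O1–C2 (retro-oxa-6π) to a vinyl o-quinone methide of ring B. This is re-closed O1–C4 to a four-membered 2-alkenyl-2H-benzoxete, and retro-[2+2] leaves a C4a≡C8a aryne plus 3-methylbut-2-enal, which supplies O1, C2, C3, C4 and both methyl groups.
2. Enabling feature: C4a lies between C8a and the oxygen-bearing C5 of ring B. That oxygen polarises the aryne so that O1 lands on C8a (next to the benzofuranyl carbon C8) and C4 lands on C4a. The C3=C2Me2 arm on the benzoxete carbon makes the opened ring an oxatriene that regains aromaticity only by closing to six atoms.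
3. The aryne comes from an o-silylaryl triflate. Silicon on C4a and the leaving oxygen on C8a are set on a resorcinol unit by two directed ortho-metalations (carbamate plus MOM ether).
4. The aryl–benzofuran bond and the furan ring come from Sonogashira coupling and 5-endo-dig closure of a ring-A ethynylphenol (prenyl by Stille coupling, alkyne by Ohira–Bestmann homologation) with the ring-B iodide.
5. Ring order: both benzene rings are bought, then the furan ring is formed (step 7), then benzoxete and pyran (both in step 10).

Key step: step 10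

Remark on the chemistry: the target has no stereocentre and its only ring alkene is cis by ring constraint, so it is achiral and the route needs no stereocontrol.

**Step 1**
Reactants: 1 5-bromo-2,4-dihydroxybenzaldehyde
Product: 2 5-bromo-2-hydroxy-4-(methoxymethoxy)benzaldehyde
Conditions: MOMCl (1.1 equiv), K2CO3, acetone, 0 °C → rt
Reagents that add atoms: chloromethyl methyl ether, COCCl
Why: Williamson-type O-alkylation; the 2-OH is held in a hydrogen bond to the formyl group, so only the free and more acidic 4-OH should be acetalised.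

**Step 2**
Reactants: 2 5-bromo-2-hydroxy-4-(methoxymethoxy)benzaldehyde
Product: 3 2-hydroxy-4-(methoxymethoxy)-5-(3-methylbut-2-en-1-yl)benzaldehyde
Conditions: tributyl(prenyl)stannane, Pd(PPh3)4 (5 mol %), DMF, 100 °C
Reagents that add atoms: tributyl(3-methylbut-2-en-1-yl)stannane, CCCC[Sn](CCCC)(CCCC)CC=C(C)C
Why: Stille cross-coupling at the only C–Br bond should deliver the linear prenyl arene, because the branched isomer would need an aryl–quaternary carbon bond and the hydrogen-bonded, electron-rich aldehyde is a poor partner for the allylstannane.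

**Step 3**
Reactants: 3 2-hydroxy-4-(methoxymethoxy)-5-(3-methylbut-2-en-1-yl)benzaldehyde
Product: 4 2-ethynyl-5-(methoxymethoxy)-4-(3-methylbut-2-en-1-yl)phenol
Conditions: Ohira–Bestmann reagent, K2CO3, MeOH, rt
Reagents that add atoms: dimethyl (1-diazo-2-oxopropyl)phosphonate, COP(=O)(OC)C(=[N+]=[N-])C(C)=O
Why: Ohira–Bestmann (Seyferth–Gilbert) homologation turns ArCHO into ArC≡CH under carbonate conditions that the free phenol, the MOM acetal and the prenyl alkene should tolerate.

**Step 4**
Reactants: 5 3-(methoxymethoxy)phenol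
Product: 6 3-(methoxymethoxy)phenyl N,N-diethylcarbamate
Conditions: ClC(O)NEt2, K2CO3, MeCN, reflux
Reagents that add atoms: N,N-diethylcarbamoyl chloride, CCN(CC)C(=O)Cl
Why: O-carbamoylation of the phenol installs the strongest oxygen-based director for the ortho-metalations and masks this oxygen as a non-nucleophile.

**Step 5**
Reactants: 6 3-(methoxymethoxy)phenyl N,N-diethylcarbamate
Product: 8 3-(methoxymethoxy)-2-(trimethylsilyl)phenyl N,N-diethylcarbamate, via C2-aryllithium 7 (not isolated)
Conditions: s-BuLi, TMEDA, THF, −78 °C; then TMSCl, −78 °C → rt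
Reagents that add atoms: chlorotrimethylsilane, C[Si](C)(C)Cl
Why: Directed ortho-metalation; the C–H between carbamate and MOM ether is acidified and chelated by both groups, so lithiation and silylation should occur only there, and the anionic ortho-Fries shift is slow at −78 °C.

**Step 6**
Reactants: 8 3-(methoxymethoxy)-2-(trimethylsilyl)phenyl N,N-diethylcarbamate
Product: 10 6-iodo-3-(methoxymethoxy)-2-(trimethylsilyl)phenyl N,N-diethylcarbamate, via C6-aryllithium 9 (not isolated)
Conditions: s-BuLi, TMEDA, THF, −78 °C; then I2, THF, −78 °C → rt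
Reagents that add atoms: iodine, II
Why: Second directed ortho-metalation; with one ortho site blocked by silicon, the carbamate (a stronger director than OMOM) should steer lithiation to its remaining ortho C–H, and iodine quenches the anion.

**Step 7**
Reactants: 4 2-ethynyl-5-(methoxymethoxy)-4-(3-methylbut-2-en-1-yl)phenol; 10 6-iodo-3-(methoxymethoxy)-2-(trimethylsilyl)phenyl N,N-diethylcarbamate
Product: 12 3-(methoxymethoxy)-6-[6-(methoxymethoxy)-5-(3-methylbut-2-en-1-yl)-1-benzofuran-2-yl]-2-(trimethylsilyl)phenyl N,N-diethylcarbamate, via diarylalkyne 11 (not isolated)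
Conditions: PdCl2(PPh3)2 (3 mol %), CuI (5 mol %), Et3N, DMF, rt → 70 °C, degassed
Reagents that add atoms: none
Why: Sonogashira coupling is followed in the same flask by metal-assisted 5-endo-dig hydroalkoxylation; only ring A carries a free ortho OH (the ring-B oxygen next to the alkyne is a carbamate), so a single benzofuran can form.

**Step 8**
Reactants: 12 the arylbenzofuran carbamate of step 7
Product: 13 3-(methoxymethoxy)-6-[6-(methoxymethoxy)-5-(3-methylbut-2-en-1-yl)-1-benzofuran-2-yl]-2-(trimethylsilyl)phenol
Conditions: LiAlH4, THF, 0 °C → rt; Rochelle salt work-up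
Reagents that add atoms: none
Why: Hydride cleavage of an aryl carbamate (acyl substitution that expels the phenoxide, then reduction of the formamide) leaves the C–Si bond, the acetals, the alkene and the benzofuran untouched.

**Step 9**
Reactants: 13 the o-silylphenol of step 8
Product: 14 3-(methoxymethoxy)-6-[6-(methoxymethoxy)-5-(3-methylbut-2-en-1-yl)-1-benzofuran-2-yl]-2-(trimethylsilyl)phenyl trifluoromethanesulfonate
Conditions: Tf2O, pyridine, CH2Cl2, −78 → 0 °C
Reagents that add atoms: trifluoromethanesulfonic anhydride, O=S(=O)(OS(=O)(=O)C(F)(F)F)C(F)(F)F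
Why: O-sulfonylation of the only free phenol under pyridine buffering gives the o-silylaryl triflate, the standard latent aryne.

**Step 10**
Reactants: 14 the o-silylaryl triflate of step 9; 15 3-methylbut-2-enal
Product: 19 bis(methoxymethyl) ether of kanzonol V, via aryne 16 (not isolated), via 2H-benzoxete 17 (not isolated), via o-quinone methide 18 (not isolated)
Conditions: CsF, MeCN, 40 °C; 14 added slowly to excess 15
Reagents that add atoms: none
Why: Fluoride attacks silicon and triflate leaves from the neighbouring carbon to give aryne 16, whose C4a≡C8a bond is distorted by the σ-withdrawing OMOM group on C5, so the carbonyl oxygen of 15 should add to the remote C8a and the carbanion developing at C4a should collapse onto the oxocarbenium carbon in an asynchronous formal [2+2] closure to the four-membered 2H-benzoxete 17 (ring O1–C4–C4a–C8a). Ring strain then drives conrotatory 4π opening of the O1–C4 bond to the dearomatised vinyl o-quinone methide 18, whose E and Z forms can interconvert through 17, and the Z,s-cis form closes by disrotatory oxa-6π electrocyclisation (O1–C2 bond), so that C3 and C2 are taken up into the ring, four atoms become six and ring B regains its aromaticity. The closest known reaction type is the annulation of arynes with α,β-unsaturated aldehydes to 2H-chromenes, backed by the aryne–aldehyde route to xanthenes that runs through the same o-quinone methides. No stereocentre has to be controlled: the sp3 carbon of 17 is transient and racemic and becomes the sp2 C4 of 19. The step needs regioselectivity, which the C5 oxygen secures because its inductive pull outweighs the weak polarisation and the bulk of the benzofuranyl group on C8, and chemoselectivity for C=O capture over the aryne-ene reaction of the prenyl chain and over a second aryne adding to 18, which slow release of 16 into a large excess of 15 and the intramolecular, aromatising 6π closure should secure. Closure of the zwitterion at the γ-carbon to a 4H-chromene is not expected, since the carbanion lies next to the carbonyl carbon and far from the CMe2 terminus.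

**Step 11**
Reactants: 19 bis(methoxymethyl) ether of kanzonol V
Product: 20 kanzonol V
Conditions: HCl (1.25 M in MeOH), MeOH/THF, 0 °C → rt
Reagents that add atoms: none
Why: Acid-catalysed acetal exchange with methanol frees both phenols under conditions mild enough that the o-prenylphenol and the 2,2-dimethylchromene should survive.

**Compound list**
1 | 5-bromo-2,4-dihydroxybenzaldehyde | O=Cc1cc(Br)c(O)cc1O | starting material
2 | 5-bromo-2-hydroxy-4-(methoxymethoxy)benzaldehyde | O=Cc1cc(Br)c(OCOC)cc1O | intermediate
3 | 2-hydroxy-4-(methoxymethoxy)-5-(3-methylbut-2-en-1-yl)benzaldehyde | CC(C)=CCc1cc(C=O)c(O)cc1OCOC | intermediate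
4 | 2-ethynyl-5-(methoxymethoxy)-4-(3-methylbut-2-en-1-yl)phenol | C#Cc1cc(CC=C(C)C)c(OCOC)cc1O | intermediate
5 | 3-(methoxymethoxy)phenol | COCOc1cccc(O)c1 | starting material
6 | 3-(methoxymethoxy)phenyl N,N-diethylcarbamate | CCN(CC)C(=O)Oc1cccc(OCOC)c1 | intermediate
7 | 2-lithio-3-(methoxymethoxy)phenyl N,N-diethylcarbamate (not isolated) | [Li]c1c(OC(=O)N(CC)CC)cccc1OCOC | intermediate
8 | 3-(methoxymethoxy)-2-(trimethylsilyl)phenyl N,N-diethylcarbamate | CCN(CC)C(=O)Oc1cccc(OCOC)c1[Si](C)(C)C | intermediate
9 | 6-lithio-3-(methoxymethoxy)-2-(trimethylsilyl)phenyl N,N-diethylcarbamate (not isolated) | [Li]c1ccc(OCOC)c([Si](C)(C)C)c1OC(=O)N(CC)CC | intermediate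
10 | 6-iodo-3-(methoxymethoxy)-2-(trimethylsilyl)phenyl N,N-diethylcarbamate | CCN(CC)C(=O)Oc1c(I)ccc(OCOC)c1[Si](C)(C)C | intermediate
11 | 6-{[2-hydroxy-4-(methoxymethoxy)-5-(3-methylbut-2-en-1-yl)phenyl]ethynyl}-3-(methoxymethoxy)-2-(trimethylsilyl)phenyl N,N-diethylcarbamate (not isolated) | CC(C)=CCc1cc(C#Cc2ccc(OCOC)c([Si](C)(C)C)c2OC(=O)N(CC)CC)c(O)cc1OCOC | intermediate
12 | 3-(methoxymethoxy)-6-[6-(methoxymethoxy)-5-(3-methylbut-2-en-1-yl)-1-benzofuran-2-yl]-2-(trimethylsilyl)phenyl N,N-diethylcarbamate | CC(C)=CCc1cc2cc(-c3ccc(OCOC)c([Si](C)(C)C)c3OC(=O)N(CC)CC)oc2cc1OCOC | intermediate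
13 | 3-(methoxymethoxy)-6-[6-(methoxymethoxy)-5-(3-methylbut-2-en-1-yl)-1-benzofuran-2-yl]-2-(trimethylsilyl)phenol | CC(C)=CCc1cc2cc(-c3ccc(OCOC)c([Si](C)(C)C)c3O)oc2cc1OCOC | intermediate
14 | 3-(methoxymethoxy)-6-[6-(methoxymethoxy)-5-(3-methylbut-2-en-1-yl)-1-benzofuran-2-yl]-2-(trimethylsilyl)phenyl trifluoromethanesulfonate | CC(C)=CCc1cc2cc(-c3ccc(OCOC)c([Si](C)(C)C)c3OS(=O)(=O)C(F)(F)F)oc2cc1OCOC | intermediate
15 | 3-methylbut-2-enal | CC(C)=CC=O | starting material
16 | ring-B aryne: 2-[4-(methoxymethoxy)-2,3-didehydrophenyl]-6-(methoxymethoxy)-5-(3-methylbut-2-en-1-yl)-1-benzofuran (not isolated) | CC(C)=CCc1cc2cc(C3=CC=C(OCOC)C#C3)oc2cc1OCOC | intermediate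
17 | 2-(2-methylprop-1-enyl)-2H-benzoxete fused to ring B, racemic (not isolated) | CC(C)=CCc1cc2cc(-c3ccc(OCOC)c4c3OC4C=C(C)C)oc2cc1OCOC | intermediate
18 | (Z)-6-(3-methylbut-2-enylidene)cyclohexa-2,4-dienone form of ring B, vinyl o-quinone methide (not isolated) | O=C1/C(=C\C=C(C)C)C(OCOC)=CC=C1c1cc2cc(CC=C(C)C)c(OCOC)cc2o1 | intermediate
19 | 5-(methoxymethoxy)-8-[6-(methoxymethoxy)-5-(3-methylbut-2-en-1-yl)-1-benzofuran-2-yl]-2,2-dimethyl-2H-chromene | CC(C)=CCc1cc2cc(-c3ccc(OCOC)c4c3OC(C)(C)C=C4)oc2cc1OCOC | intermediate
20 | kanzonol V | CC(C)=CCc1cc2cc(-c3ccc(O)c4c3OC(C)(C)C=C4)oc2cc1O | target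

**Total step count:** 11.
**Longest linear sequence:** 8 (steps 4–11; the branch through steps 1–3 and 7–11 is equally long).

**Steps most likely to fail**

Step 10. Capture of the aryne by the weakly nucleophilic carbonyl oxygen may be outrun by three processes: ene reaction at the prenyl chain, addition of a second aryne to the opened ring, or fluoride-induced self-condensation of the enal. Attack at the wrong aryne carbon would erode regiocontrol.
- The fallback sets out from 14 and comes back at 19.
- It replaces the aldehyde by a far better arynophile, 3-methylbut-2-enoic acid (CsF, THF, sealed tube, heat).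
- The carboxylate should add to C8a of aryne 16. The aryl anion should attack its own ester carbonyl through a four-membered benzoxete alkoxide that opens to the o-hydroxyaryl 2-methylpropenyl ketone F1.
- This closes by 6-endo-trig oxa-Michael addition to the 2,2-dimethylchroman-4-one F2.
- NaBH4 in MeOH should give the racemic chroman-4-ol F3.
- Mesylation with in-situ elimination (MsCl, Et3N, CH2Cl2, 0 °C → rt) should give 19.

Step 3. The phenoxide formed under carbonate conditions pushes electron density into the formyl group, so addition of the diazophosphonate anion may stall. The electron-rich ethynylphenol may also cyclise or oligomerise on handling.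
- The fallback avoids the alkyne. It sets out from 3 and from aryllithium 9 (made from 8 as in step 6) and comes back at 12.
- Ramirez olefination of 3 (CBr4, PPh3, Et3N, CH2Cl2, 0 °C) should give the gem-dibromovinylphenol F4.
- Copper-catalysed intramolecular C–O coupling (CuI, K3PO4, THF, 80 °C) should give the 2-bromobenzofuran F5.
- Transmetalation of 9 with ZnCl2 gives the arylzinc chloride F6.
- Negishi coupling of F5 with F6 (Pd(PPh3)4, THF, 50 °C) should give 12, so that steps 3, 7 and the iodination are bypassed.

Step 11. Acid may trigger cyclisation of the freed phenol onto the neighbouring prenyl alkene, or addition of methanol across the electron-rich pyran alkene, before both acetals are gone.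
- The fallback sets out from 19 and comes back at 20 without any Brønsted acid.
- TMSOTf and 2,2'-bipyridyl in MeCN at 0 °C should exchange both aryl acetals for silyl groups to give the bis(trimethylsilyl) ether F7.
- Water at rt then hydrolyses F7 to 20.

**Further compounds**
F1 | step 10 | 1-{2-hydroxy-6-(methoxymethoxy)-3-[6-(methoxymethoxy)-5-(3-methylbut-2-en-1-yl)-1-benzofuran-2-yl]phenyl}-3-methylbut-2-en-1-one | CC(C)=CCc1cc2cc(-c3ccc(OCOC)c(C(=O)C=C(C)C)c3O)oc2cc1OCOC
F2 | step 10 | 5-(methoxymethoxy)-8-[6-(methoxymethoxy)-5-(3-methylbut-2-en-1-yl)-1-benzofuran-2-yl]-2,2-dimethylchroman-4-one | CC(C)=CCc1cc2cc(-c3ccc(OCOC)c4c3OC(C)(C)CC4=O)oc2cc1OCOC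
F3 | step 10 | racemic 5-(methoxymethoxy)-8-[6-(methoxymethoxy)-5-(3-methylbut-2-en-1-yl)-1-benzofuran-2-yl]-2,2-dimethylchroman-4-ol | CC(C)=CCc1cc2cc(-c3ccc(OCOC)c4c3OC(C)(C)CC4O)oc2cc1OCOC
F4 | step 3 | 2-(2,2-dibromovinyl)-5-(methoxymethoxy)-4-(3-methylbut-2-en-1-yl)phenol | CC(C)=CCc1cc(C=C(Br)Br)c(O)cc1OCOC
F5 | step 3 | 2-bromo-6-(methoxymethoxy)-5-(3-methylbut-2-en-1-yl)-1-benzofuran | CC(C)=CCc1cc2cc(Br)oc2cc1OCOC
F6 | step 3 | {2-[(diethylcarbamoyl)oxy]-4-(methoxymethoxy)-3-(trimethylsilyl)phenyl}zinc chloride | Cl[Zn]c1ccc(OCOC)c([Si](C)(C)C)c1OC(=O)N(CC)CC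
F7 | step 11 | bis(trimethylsilyl) ether of kanzonol V | CC(C)=CCc1cc2cc(-c3ccc(O[Si](C)(C)C)c4c3OC(C)(C)C=C4)oc2cc1O[Si](C)(C)C
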